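The flask is slow, and I used that: in delta, 34% of the Q was still free at 15.0 min, so for your quick number I reckoned with the fraction left and built no scheme. You guessed that the Q left goes inversely as the G charged, which puts green at 0.500 of amber.

common to all: Q 0.40 M
- delta: G 0.28 M; run made earlier
- epsilon: G 0.52 M; run made earlier
- gamma: G 0.93 M; run made earlier
- amber: G 0.400 M; time 15 min
- green: G 0.800 M; time 15 min

| run | time / min | J / % | X / % | Q / % |
|---|---|---|---|---|
| delta | 2.00 | 4 | 2 | 83 |
| delta | 5.00 | 13 | 2 | 64 |
| delta | 10.0 | 17 | 4 | 42 |
| delta | 15.0 | 19 | 0 | 34 |
| epsilon | 2.00 | 10 | 1 | 79 |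
| epsilon | 5.00 | 18 | 0 | 61 |
| epsilon | 10.0 | 26 | 8 | 36 |
| epsilon | 15.0 | 25 | 11 | 26 |
| gamma | 4.00 | 26 | 3 | 51 |
| gamma | 8.00 | 32 | 10 | 32 |
| gamma | 12.0 | 32 | 16 | 19 |
| gamma | 15.0 | 28 | 22 | 16 |

(readings scatter by 1.5 percentage points)

1. which of these there is most of at the end, counted by the Q in it, amber (J / X / Q)
2. which of these there is most of at the end, counted by the Q in it, green (J / X / Q)
3. how much there is at the end of the one of these that leads, in percent of the Q charged: amber
4. how much there is at the end of the one of these that leads, in percent of the Q charged: green

- the analysis behind the earlier runs scatters by 1.5 percentage points, standard deviation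
- a reading or a percentage of X counts all its forms, free or not
- a reading of Q is of its free form alone

I plotted ln of the fraction of Q left at 15 min against cG, the pseudo-first-order way of reckoning, which holds while G stays near its charge. I call the fall of that logarithm per unit of cG the G slope: delta and gamma gave 1.16 M⁻¹. Epsilon, which I had not used, came out at 25.7% against a reading of 26%, with a scatter of 1.5 percentage points. So I put amber at 29.6% and green at 18.6%. That makes the green-to-amber factor 0.629, which is more Q than your guess leaves.

For J I drew straight lines between the final readings. Amber came to 22.0%, less than its Q, so I had Q leading there. Green came to 27.0%, more than its Q and more than its X, which the same line put at 18.5%, so I had J leading there.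

The forecast gave Q at 30% for amber and, in its words “J leads”, J at 28% for green, a J higher than mine. The flasks gave Q at 29.4% in amber and J at 29.9% in green, where Q stood at 18.8%.

    G + J → X + Z (k = 0.0828 M⁻¹ min⁻¹)
    G + X ⇌ E, settled at all times (K = 3.28 M⁻¹)
    Q + G → J + Z (k = 0.109 M⁻¹ min⁻¹)
    Q ⇌ D (K = 2.43, k = 0.0652 min⁻¹)

In amber at 15.0 min, the forward passing of Q into D, taken by itself, used Q 2.4 times as fast as Q + G into J + Z. At 4.19 min that ratio was 1.8; both ratios count the forward step alone, and D also returns to Q. The G slope's factor of 0.629 stood against 0.637 from the two flasks.

For a further flask, like amber but with 1.6 M of G, more than gamma had, the G slope gave 7.36% of Q left. The computed flask gave 7.88%.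

The runs are simulated for an exercise; noise was put on by code.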